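The benzo ring of the 2-arylbenzofuran carries neighbouring oxygens at C5 (OH) and C6 (OMe) beside the C7 prenyl group, so the C5–C6 bond is disconnected. A 2,3,5-trisubstituted furan is built first; its C2 arm is an α-prenyl acetic acid and its C3 arm a 2-(methoxymethoxy)vinyl ether. Dehydration of the acid to the ketene sets up a 6π electrocyclisation across the furan C2=C3 bond (the future C7a=C3a bond) that forms C5–C6, closes the benzo ring and, after enolisation, leaves C6 as a free phenol next to a protected C5 oxygen. Methylation at C6 and removal of both MOM groups finish the synthesis.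

Key step: step 11

Remark: step 10 is expected to give 17 as an E/Z mixture; the E isomer is drawn and both isomers are carried into step 11, because C5 ends as an aromatic carbon.
Remark: (hydroxymethyl)diphenylphosphine oxide 14 is taken as a purchasable reagent.

Step 1
Reactants: 1 3',5'-dihydroxyacetophenone
Product: 2 3'-hydroxy-5'-methoxyacetophenone
Conditions: MeI (1.0 equiv), K2CO3 (1.0 equiv), acetone, reflux
Reagents that add atoms: iodomethane CI
Why: Williamson O-methylation of one of two equivalent phenols with one equivalent of MeI should give the mono-ether as the main component of a statistical mixture, from which it is separated by chromatography while recovered 1 is recycled.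

Step 2
Reactants: 2 3'-hydroxy-5'-methoxyacetophenone
Product: 3 3'-methoxy-5'-(methoxymethoxy)acetophenone
Conditions: MeOCH2Cl, i-Pr2NEt, CH2Cl2, 0 °C → rt
Reagents that add atoms: chloromethyl methyl ether COCCl
Why: Williamson-type O-alkylation of the remaining phenol with the reactive α-chloro ether gives the MOM acetal, which is stable to the basic, hydridic and organometallic steps that follow.

Step 3
Reactants: 3 3'-methoxy-5'-(methoxymethoxy)acetophenone
Product: 5 2-bromo-1-[3-methoxy-5-(methoxymethoxy)phenyl]ethanone, via silyl enol ether 4 (not isolated)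
Conditions: LiN(SiMe3)2, Me3SiCl, THF, −78 °C; then NBS, THF, −78 → 0 °C
Reagents that add atoms: N-bromosuccinimide O=C1CCC(=O)N1Br; chlorotrimethylsilane C[Si](C)(C)Cl (silicon kept in 4 only)
Why: Kinetic enolisation and O-silylation of the methyl ketone followed by electrophilic bromination of the silyl enol ether is a regiospecific α-bromination that releases no HBr, so the MOM acetal and the electron-rich ring should stay untouched.

Step 4
Reactants: 5 2-bromo-1-[3-methoxy-5-(methoxymethoxy)phenyl]ethanone; 6 diethyl acetonedicarboxylate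
Product: 8 ethyl 2-(2-ethoxy-2-oxoethyl)-5-[3-methoxy-5-(methoxymethoxy)phenyl]furan-3-carboxylate, via tricarbonyl adduct 7 (not isolated)
Conditions: 6 (1.5 equiv), NaH (1.0 equiv), THF, 0 °C, then 5; crude 7: TsOH·H2O (5 mol %), 4 Å molecular sieves, toluene, 70 °C
Reagents that add atoms: none
Why: SN2 C-alkylation of the stabilised β-keto ester enolate by the phenacyl bromide gives a 1,4-diketone whose Paal–Knorr cyclodehydration can only place the aryl group at C5, the ester at C3 and the acetate arm at C2 of the furan; low acid loading, sieves and moderate temperature are chosen to spare the aryl MOM ether.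

Step 5
Reactants: 8 ethyl 2-(2-ethoxy-2-oxoethyl)-5-[3-methoxy-5-(methoxymethoxy)phenyl]furan-3-carboxylate
Product: 9 {3-(ethoxycarbonyl)-5-[3-methoxy-5-(methoxymethoxy)phenyl]furan-2-yl}acetic acid
Conditions: LiOH·H2O (1.1 equiv), THF/H2O, 0 °C → rt; then cold 1 M HCl to pH 3
Reagents that add atoms: lithium hydroxide [Li+].[OH-]
Why: Chemoselective saponification, since hydroxide attacks the unconjugated, unhindered acetate ester much faster than the furan-3-carboxylate, which is deactivated by conjugation with the electron-rich ring and shielded by the C2 substituent; the free acid then protects this arm in steps 7 and 8.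

Step 6
Reactants: 9 {3-(ethoxycarbonyl)-5-[3-methoxy-5-(methoxymethoxy)phenyl]furan-2-yl}acetic acid; 10 prenyl bromide
Product: 11 2-{3-(ethoxycarbonyl)-5-[3-methoxy-5-(methoxymethoxy)phenyl]furan-2-yl}-5-methylhex-4-enoic acid (racemic)
Conditions: LiN(i-Pr)2 (2.2 equiv), THF, −78 °C; 10 (1.1 equiv), −78 → 0 °C; cold 1 M HCl work-up
Reagents that add atoms: none
Why: Enolate alkylation of the carboxylic acid dianion (carboxylate plus furyl-stabilised α-carbanion) at the primary carbon of the allylic bromide (SN2); the new α-stereocentre forms racemic and is erased when the ketene is made.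

Step 7
Reactants: 11 2-{3-(ethoxycarbonyl)-5-[3-methoxy-5-(methoxymethoxy)phenyl]furan-2-yl}-5-methylhex-4-enoic acid (racemic)
Product: 12 2-{3-[methoxy(methyl)carbamoyl]-5-[3-methoxy-5-(methoxymethoxy)phenyl]furan-2-yl}-5-methylhex-4-enoic acid (racemic)
Conditions: MeNH(OMe)·HCl (3 equiv), i-PrMgCl (7 equiv), THF, −20 → 0 °C; aq. HCl to pH 3
Reagents that add atoms: N,O-dimethylhydroxylamine hydrochloride CNOC.Cl
Why: Ester aminolysis by the chloromagnesium amide of N,O-dimethylhydroxylamine (Weinreb amide synthesis) should convert only the ring ester, because the neighbouring acid is present as an unreactive magnesium carboxylate.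

Step 8
Reactants: 12 2-{3-[methoxy(methyl)carbamoyl]-5-[3-methoxy-5-(methoxymethoxy)phenyl]furan-2-yl}-5-methylhex-4-enoic acid (racemic)
Product: 13 2-{3-formyl-5-[3-methoxy-5-(methoxymethoxy)phenyl]furan-2-yl}-5-methylhex-4-enoic acid (racemic)
Conditions: i-Bu2AlH (2.5 equiv), THF, −78 °C; aq. potassium sodium tartrate (KNaC4H4O6), then pH 4
Reagents that add atoms: none
Why: Hydride reduction of the N-methoxy-N-methylamide stops at a chelated tetrahedral aluminium intermediate that gives the aldehyde on work-up (Weinreb aldehyde synthesis), while the aluminium carboxylate is not reduced at −78 °C; the alcohol stage, which would lactonise onto the acid arm, is never passed.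

Step 9
Reactants: 14 (hydroxymethyl)diphenylphosphine oxide
Product: 15 [(methoxymethoxy)methyl]diphenylphosphine oxide
Conditions: MeOCH2Cl, i-Pr2NEt, CH2Cl2, 0 °C → rt
Reagents that add atoms: chloromethyl methyl ether COCCl
Why: Standard MOM protection (O-alkylation of a primary alcohol with an α-chloro ether under amine base) turns the purchasable phosphine oxide into the reagent that delivers the C5 carbon together with its protected oxygen.

Step 10
Reactants: 13 2-{3-formyl-5-[3-methoxy-5-(methoxymethoxy)phenyl]furan-2-yl}-5-methylhex-4-enoic acid (racemic); 15 [(methoxymethoxy)methyl]diphenylphosphine oxide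
Product: 17 2-{3-[(E)-2-(methoxymethoxy)ethenyl]-5-[3-methoxy-5-(methoxymethoxy)phenyl]furan-2-yl}-5-methylhex-4-enoic acid (racemic; E isomer drawn), via hydroxy phosphine oxide adduct 16 (not isolated)
Conditions: 15 (2.3 equiv), LiN(i-Pr)2 (2.2 equiv), THF, −78 °C; 13; then KOt-Bu (2.5 equiv), −78 → 40 °C; aq. NaH2PO4 (pH 5), product used promptly
Reagents that add atoms: none
Why: Horner–Wittig olefination, in which the lithiated α-alkoxy phosphine oxide adds to the aldehyde (the first equivalent only deprotonates the acid) and the potassium alkoxide of 16 undergoes syn-elimination of diphenylphosphinate to give the enol ether, whose geometry need not be controlled.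

Step 11
Reactants: 17 2-{3-[(E)-2-(methoxymethoxy)ethenyl]-5-[3-methoxy-5-(methoxymethoxy)phenyl]furan-2-yl}-5-methylhex-4-enoic acid (racemic; E isomer drawn)
Product: 21 5-(methoxymethoxy)-2-[3-methoxy-5-(methoxymethoxy)phenyl]-7-(3-methylbut-2-en-1-yl)-1-benzofuran-6-ol, via acid chloride 18 (not isolated), via ketene 19 (not isolated), via cyclohexadienone 20 (not isolated)
Conditions: 1-chloro-N,N,2-trimethylprop-1-en-1-amine (1.1 equiv), CH2Cl2, 0 °C; then slow addition (syringe pump) to Et3N (5 equiv), toluene, 80 °C, final 0.005 M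
Reagents that add atoms: 1-chloro-N,N,2-trimethylprop-1-en-1-amine CC(C)=C(Cl)N(C)C (chlorine kept in 18 only)
Why: The acid is converted under neutral conditions into acid chloride 18, which Et3N dehydrochlorinates to the aryl(alkyl)ketene 19; its C=C bond, the furan C2=C3 bond (the future C7a=C3a bond) and the enol ether C=C bond form a 1,3,5-hexatriene that the furan holds s-cis. Thermal disrotatory 6π electrocyclisation joins the ketene carbonyl carbon (C6) to the oxygen-bearing enol ether carbon (C5) and closes the six-membered benzo ring as 2,4-cyclohexadienone 20, which tautomerises under the amine to phenol 21 and so regains furan aromaticity irreversibly. The closest known reaction type is the electrocyclic closure of dienylketenes to phenols used in ketene-based benzannulations, for example the anhydride-mediated cyclisation of Stobbe half-esters to benzofurans. No stereocentre survives, since the α-centre of 17 is planarised in 19 and C5 of 20 becomes aromatic, so E and Z enol ethers converge. Cyclisation must outrun ketene dimerisation, O-acylation of the product phenol and attack of the nucleophilic enol ether carbon C4 on the acyl carbon (five-membered ring); slow addition at high dilution, the absence of free HCl or Lewis acid and the furan-enforced geometry of the concerted pathway should secure this.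

Step 12
Reactants: 21 5-(methoxymethoxy)-2-[3-methoxy-5-(methoxymethoxy)phenyl]-7-(3-methylbut-2-en-1-yl)-1-benzofuran-6-ol
Product: 22 6-methoxy-5-(methoxymethoxy)-2-[3-methoxy-5-(methoxymethoxy)phenyl]-7-(3-methylbut-2-en-1-yl)-1-benzofuran
Conditions: MeI, K2CO3, DMF, rt → 40 °C
Reagents that add atoms: iodomethane CI
Why: Williamson O-methylation of the only free phenol (C6–OH), the two other phenolic oxygens being blocked as MOM acetals, fixes the C5/C6 oxygen pattern.

Step 13
Reactants: 22 6-methoxy-5-(methoxymethoxy)-2-[3-methoxy-5-(methoxymethoxy)phenyl]-7-(3-methylbut-2-en-1-yl)-1-benzofuran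
Product: 23 Dinklagein A
Conditions: HCl (1.25 M in MeOH), THF, 40 °C
Reagents that add atoms: none
Why: Acid-catalysed acetal exchange with methanol removes both aryl MOM ethers as dimethoxymethane; the prenyl group should survive because no free phenol sits ortho to it (C6 carries OMe, C7a the ring oxygen), so chroman formation is impossible.

Compound list
1 | 3',5'-dihydroxyacetophenone | CC(=O)c1cc(O)cc(O)c1 | starting material
2 | 3'-hydroxy-5'-methoxyacetophenone | CC(=O)c1cc(O)cc(OC)c1 | intermediate
3 | 3'-methoxy-5'-(methoxymethoxy)acetophenone | CC(=O)c1cc(OC)cc(OCOC)c1 | intermediate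
4 | trimethyl({1-[3-methoxy-5-(methoxymethoxy)phenyl]ethenyl}oxy)silane | C=C(O[Si](C)(C)C)c1cc(OC)cc(OCOC)c1 | intermediate
5 | 2-bromo-1-[3-methoxy-5-(methoxymethoxy)phenyl]ethanone | O=C(CBr)c1cc(OC)cc(OCOC)c1 | intermediate
6 | diethyl acetonedicarboxylate (diethyl 3-oxopentanedioate) | CCOC(=O)CC(=O)CC(=O)OCC | starting material
7 | diethyl 2-{2-[3-methoxy-5-(methoxymethoxy)phenyl]-2-oxoethyl}-3-oxopentanedioate (racemic) | CCOC(=O)CC(=O)C(CC(=O)c1cc(OC)cc(OCOC)c1)C(=O)OCC | intermediate
8 | ethyl 2-(2-ethoxy-2-oxoethyl)-5-[3-methoxy-5-(methoxymethoxy)phenyl]furan-3-carboxylate | CCOC(=O)Cc1oc(-c2cc(OC)cc(OCOC)c2)cc1C(=O)OCC | intermediate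
9 | {3-(ethoxycarbonyl)-5-[3-methoxy-5-(methoxymethoxy)phenyl]furan-2-yl}acetic acid | CCOC(=O)c1cc(-c2cc(OC)cc(OCOC)c2)oc1CC(=O)O | intermediate
10 | prenyl bromide (1-bromo-3-methylbut-2-ene) | CC(C)=CCBr | starting material
11 | 2-{3-(ethoxycarbonyl)-5-[3-methoxy-5-(methoxymethoxy)phenyl]furan-2-yl}-5-methylhex-4-enoic acid (racemic) | CCOC(=O)c1cc(-c2cc(OC)cc(OCOC)c2)oc1C(CC=C(C)C)C(=O)O | intermediate
12 | 2-{3-[methoxy(methyl)carbamoyl]-5-[3-methoxy-5-(methoxymethoxy)phenyl]furan-2-yl}-5-methylhex-4-enoic acid (racemic) | CON(C)C(=O)c1cc(-c2cc(OC)cc(OCOC)c2)oc1C(CC=C(C)C)C(=O)O | intermediate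
13 | 2-{3-formyl-5-[3-methoxy-5-(methoxymethoxy)phenyl]furan-2-yl}-5-methylhex-4-enoic acid (racemic) | O=Cc1cc(-c2cc(OC)cc(OCOC)c2)oc1C(CC=C(C)C)C(=O)O | intermediate
14 | (hydroxymethyl)diphenylphosphine oxide | OCP(=O)(c1ccccc1)c1ccccc1 | starting material
15 | [(methoxymethoxy)methyl]diphenylphosphine oxide | COCOCP(=O)(c1ccccc1)c1ccccc1 | intermediate
16 | 2-{3-[2-(diphenylphosphoryl)-1-hydroxy-2-(methoxymethoxy)ethyl]-5-[3-methoxy-5-(methoxymethoxy)phenyl]furan-2-yl}-5-methylhex-4-enoic acid (mixture of diastereomers, present as its alkoxide carboxylate) | COCOC(C(O)c1cc(-c2cc(OC)cc(OCOC)c2)oc1C(CC=C(C)C)C(=O)O)P(=O)(c1ccccc1)c1ccccc1 | intermediate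
17 | 2-{3-[(E)-2-(methoxymethoxy)ethenyl]-5-[3-methoxy-5-(methoxymethoxy)phenyl]furan-2-yl}-5-methylhex-4-enoic acid (racemic; E isomer drawn) | COCO/C=C/c1cc(-c2cc(OC)cc(OCOC)c2)oc1C(CC=C(C)C)C(=O)O | intermediate
18 | 2-{3-[(E)-2-(methoxymethoxy)ethenyl]-5-[3-methoxy-5-(methoxymethoxy)phenyl]furan-2-yl}-5-methylhex-4-enoyl chloride (racemic) | COCO/C=C/c1cc(-c2cc(OC)cc(OCOC)c2)oc1C(CC=C(C)C)C(=O)Cl | intermediate
19 | 2-{3-[(E)-2-(methoxymethoxy)ethenyl]-5-[3-methoxy-5-(methoxymethoxy)phenyl]furan-2-yl}-5-methylhexa-1,4-dien-1-one (ketene) | COCO/C=C/c1cc(-c2cc(OC)cc(OCOC)c2)oc1C(CC=C(C)C)=C=O | intermediate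
20 | 5-(methoxymethoxy)-2-[3-methoxy-5-(methoxymethoxy)phenyl]-7-(3-methylbut-2-en-1-yl)-1-benzofuran-6(5H)-one (racemic) | COCOC1C=C2C=C(-c3cc(OC)cc(OCOC)c3)OC2=C(CC=C(C)C)C1=O | intermediate
21 | 5-(methoxymethoxy)-2-[3-methoxy-5-(methoxymethoxy)phenyl]-7-(3-methylbut-2-en-1-yl)-1-benzofuran-6-ol | COCOc1cc2cc(-c3cc(OC)cc(OCOC)c3)oc2c(CC=C(C)C)c1O | intermediate
22 | 6-methoxy-5-(methoxymethoxy)-2-[3-methoxy-5-(methoxymethoxy)phenyl]-7-(3-methylbut-2-en-1-yl)-1-benzofuran | COCOc1cc2cc(-c3cc(OC)cc(OCOC)c3)oc2c(CC=C(C)C)c1OC | intermediate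
23 | Dinklagein A, 2-(3-hydroxy-5-methoxyphenyl)-6-methoxy-7-(3-methylbut-2-en-1-yl)-1-benzofuran-5-ol | COc1cc(O)cc(-c2cc3cc(O)c(OC)c(CC=C(C)C)c3o2)c1 | target

Total step count: 13. Longest linear sequence: 12 steps (steps 1–8 and 10–13; step 9 prepares the olefination reagent).

Steps most likely to fail

Step 11. The ketene may be diverted before it cyclises: by dimerisation, by acylation of the product phenol or of the enol ether carbon C4 by the activated acid, or by acid-induced loss of the enol ether. The fallback sets out from 17 and comes back at 21, and it releases the ketene from an ester enolate so that no acylating species is present. Acid 17 would be esterified with phenol (dicyclohexylcarbodiimide, catalytic 4-dimethylaminopyridine, CH2Cl2) to give phenyl 2-{3-[(E)-2-(methoxymethoxy)ethenyl]-5-[3-methoxy-5-(methoxymethoxy)phenyl]furan-2-yl}-5-methylhex-4-enoate F1. Complete enolisation of F1 with KN(SiMe3)2 in THF at −78 °C and warming should expel phenoxide (E1cB fragmentation of an aryl ester enolate) to give ketene 19. The same electrocyclisation and tautomerisation then deliver 21 as its phenoxide, which is protonated on work-up.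

Step 7. Aminolysis of the hindered, electron-rich ring ester next to the magnesium carboxylate may stall, or the magnesium amide may deprotonate the acidic α-carbon and so deactivate the ester. The fallback sets out from 11 and comes back at 17. LiBH4 in THF/MeOH should reduce the ring ester while the lithium carboxylate is inert. Acidification lets the hydroxy acid close to the δ-lactone 2-[3-methoxy-5-(methoxymethoxy)phenyl]-7-(3-methylbut-2-en-1-yl)-4,7-dihydro-6H-furo[3,2-c]pyran-6-one F2. F2 would be opened in K2CO3/MeOH and the furyl carbinol of the open form oxidised in the same flask with activated MnO2 to methyl 2-{3-formyl-5-[3-methoxy-5-(methoxymethoxy)phenyl]furan-2-yl}-5-methylhex-4-enoate F3. Horner–Wittig olefination of F3 with 15 under the conditions of step 10 gives methyl 2-{3-[(E)-2-(methoxymethoxy)ethenyl]-5-[3-methoxy-5-(methoxymethoxy)phenyl]furan-2-yl}-5-methylhex-4-enoate F4, and saponification with LiOH in THF/MeOH/H2O returns 17.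

Step 4. The aryl MOM acetal may be lost under the acid needed for cyclodehydration, and 7 may be diverted by intramolecular aldol condensation if the acid is too weak to cyclise it quickly. The fallback sets out from 7 and comes back at 8. Crude 7 would be cyclised with a full equivalent of TsOH·H2O in toluene at 100 °C, accepting cleavage of the acetal, to give ethyl 2-(2-ethoxy-2-oxoethyl)-5-(3-hydroxy-5-methoxyphenyl)furan-3-carboxylate F5. The free phenol of F5 is then protected again with MeOCH2Cl and i-Pr2NEt in CH2Cl2 to give 8.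

Further compounds
F1 | step 11 | phenyl 2-{3-[(E)-2-(methoxymethoxy)ethenyl]-5-[3-methoxy-5-(methoxymethoxy)phenyl]furan-2-yl}-5-methylhex-4-enoate (racemic) | COCO/C=C/c1cc(-c2cc(OC)cc(OCOC)c2)oc1C(CC=C(C)C)C(=O)Oc1ccccc1
F2 | step 7 | 2-[3-methoxy-5-(methoxymethoxy)phenyl]-7-(3-methylbut-2-en-1-yl)-4,7-dihydro-6H-furo[3,2-c]pyran-6-one (racemic) | O=C1OCc2cc(-c3cc(OC)cc(OCOC)c3)oc2C1CC=C(C)C
F3 | step 7 | methyl 2-{3-formyl-5-[3-methoxy-5-(methoxymethoxy)phenyl]furan-2-yl}-5-methylhex-4-enoate (racemic) | COC(=O)C(CC=C(C)C)c1oc(-c2cc(OC)cc(OCOC)c2)cc1C=O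
F4 | step 7 | methyl 2-{3-[(E)-2-(methoxymethoxy)ethenyl]-5-[3-methoxy-5-(methoxymethoxy)phenyl]furan-2-yl}-5-methylhex-4-enoate (racemic; E isomer drawn) | COCO/C=C/c1cc(-c2cc(OC)cc(OCOC)c2)oc1C(CC=C(C)C)C(=O)OC
F5 | step 4 | ethyl 2-(2-ethoxy-2-oxoethyl)-5-(3-hydroxy-5-methoxyphenyl)furan-3-carboxylate | CCOC(=O)Cc1oc(-c2cc(O)cc(OC)c2)cc1C(=O)OCC
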